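**Plan**

- The retrosynthesis first cuts both aryl–C(β) bonds of the two cinnamoyl units (a twofold Heck arylation), then the two amide C–N bonds of the resulting bis(acrylamide). This leaves spermidine, acryloyl chloride and 4-bromocatechol.
- The enabling feature is that each 3,4-dihydroxyphenyl ring is joined through its C1 to the β-carbon of an E-acrylamide (Ar–CH=CH–C(=O)–NH). Both sp2–sp2 bonds can therefore be made last, on an intact polyamine carrying two terminal CH2=CH–C(=O)–NH groups.
- Forward: spermidine is differentiated (N1/N8 as trifluoroacetamides, N4 as Boc), the chain ends are freed and acryloylated, and ketal-masked 4-bromocatechol is attached at both ends in one Heck operation. One acid treatment then removes the Boc group and both ketals.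
- No ring of the target is built (both benzene rings are bought; only the temporary dioxole ketal ring is made), and there are no stereocentres. The two E double bonds come from the syn-insertion/syn-β-hydride-elimination course of the Heck step.

Key step: step 5

Remark: the target is drawn as the free secondary amine, so the salt formed in the acid deprotection (10) is neutralised within the same step.
Remark: steps that act on two like chain ends or on several acid-labile groups at once (1, 2, 3, 5, 6) are written as single transformations; their partly reacted species are driven on with excess reagent and are not numbered.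

**Route**

Step 1
Reactants: 1 spermidine
Product: 3 N4-Boc-N1,N8-bis(trifluoroacetyl)spermidine, via spermidine bis(trifluoroacetamide) 2 (not isolated)
Conditions: CF3CO2Et (2.1 equiv), MeOH, −78 → 0 °C; then Boc2O (1.3 equiv), 0 °C → rt
Reagents that add atoms: ethyl trifluoroacetate, CCOC(=O)C(F)(F)F; di-tert-butyl dicarbonate, CC(C)(C)OC(=O)OC(=O)OC(C)(C)C
Why: Ethyl trifluoroacetate is a mild acyl donor that undergoes aminolysis by the two unhindered primary amines much faster than by the secondary N4 (chemoselective N-trifluoroacetylation), so N4 is the only basic nitrogen left to form the tert-butyl carbamate with Boc2O in the same flask.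

Step 2
Reactants: 3 N4-Boc-N1,N8-bis(trifluoroacetyl)spermidine
Product: 4 N4-Boc-spermidine (tert-butyl N-(4-aminobutyl)-N-(3-aminopropyl)carbamate)
Conditions: K2CO3 (5 equiv), MeOH/H2O (10:1), 60 °C
Reagents that add atoms: none
Why: Carbonate-mediated solvolysis of trifluoroacetamides is fast because the CF3 group makes the amide carbonyl strongly electrophilic, whereas the tert-butyl carbamate is inert to mild base, so only the two chain ends are unmasked.

Step 3
Reactants: 4 N4-Boc-spermidine; 5 acryloyl chloride
Product: 6 N1,N8-bis(acryloyl)-N4-Boc-spermidine
Conditions: 5 (2.2 equiv), Et3N (3 equiv), CH2Cl2, −20 → 0 °C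
Reagents that add atoms: none
Why: Schotten–Baumann-type N-acylation of primary amines by an acid chloride at low temperature is far faster than conjugate addition to the acrylamide being formed, and the carbamate-blocked N4 cannot take part in aza-Michael addition.

Step 4
Reactants: 7 4-bromocatechol
Product: 8 5-bromo-2,2-dimethyl-1,3-benzodioxole
Conditions: 2,2-dimethoxypropane (3 equiv), TsOH·H2O (5 mol %), toluene, reflux, Soxhlet return over CaCl2
Reagents that add atoms: 2,2-dimethoxypropane, COC(C)(C)OC
Why: Acid-catalysed transketalisation of the ortho-dihydroxy unit with 2,2-dimethoxypropane gives the five-membered cyclic ketal, and trapping the liberated methanol on CaCl2 drives the equilibrium to completion while the aryl bromide is unaffected.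

Step 5
Reactants: 6 N1,N8-bis(acryloyl)-N4-Boc-spermidine; 8 5-bromo-2,2-dimethyl-1,3-benzodioxole
Product: 9 N4-Boc-N1,N8-bis(caffeoyl)spermidine bis(acetonide) (both alkenes E)
Conditions: 8 (2.6 equiv), Pd(OAc)2 (10 mol %), P(o-tolyl)3 (30 mol %), Et3N (5 equiv), BHT (trace), degassed DMF, 100 °C, argon
Reagents that add atoms: none
Why: Pd(OAc)2 is reduced in the flask by the phosphine and amine to zerovalent palladium, which inserts into the C–Br bond of 8; the arylpalladium bromide then adds syn across the acrylamide C=C with the aryl group delivered to the unsubstituted CH2 terminus, and C–C rotation followed by syn β-hydride elimination releases the cinnamamide while Et3N takes up HBr and returns the metal to the zerovalent state. The closest known reaction type is the Mizoroki–Heck arylation of N-alkyl acrylamides and acrylates with aryl bromides under Pd(OAc)2/P(o-tolyl)3, here run twice on one substrate. No ring closes and no stereocentre is created, so the only selectivities needed are β-regiochemistry and E geometry at each of the two new alkenes. β-Arylation is secured by the polarised, monosubstituted acrylamide (the aryl group migrates to the electron-poor, unhindered terminus), and E geometry by syn elimination through the conformer in which aryl and carboxamide are anti. The two acrylamide ends are electronically identical and insulated from each other by the saturated chain, so each couples independently and the excess of 8 carries mono-arylated material on to 9. The isopropylidene ketal keeps the catechol from chelating or reducing palladium, and the Boc carbamate blocks the only nitrogen that could undergo aza-Michael addition or bind the catalyst.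

Step 6
Reactants: 9 N4-Boc-N1,N8-bis(caffeoyl)spermidine bis(acetonide)
Product: 11 N1,N8-bis[(E)-caffeoyl]spermidine (free base), via target trifluoroacetate salt 10 (not isolated)
Conditions: TFA/H2O (9:1), 0 °C → rt, argon, dark; evaporate; then degassed NaHCO3 (aq) to pH 8, argon; C18 chromatography
Reagents that add atoms: none
Why: Aqueous trifluoroacetic acid effects acidolysis of the tert-butyl carbamate (loss of 2-methylpropene and CO2) and hydrolysis of both catechol isopropylidene ketals in one operation with water as the cation trap, the secondary amides and E-alkenes being inert; bicarbonate neutralisation under argon then frees the amine without exposing the catechols to strong base.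

**Compound list**

1 | spermidine, N-(3-aminopropyl)butane-1,4-diamine | NCCCCNCCCN | starting material
2 | N1,N8-bis(trifluoroacetyl)spermidine, N4 free (formed in the flask, not isolated) | O=C(NCCCCNCCCNC(=O)C(F)(F)F)C(F)(F)F | intermediate
3 | N4-Boc-N1,N8-bis(trifluoroacetyl)spermidine | CC(C)(C)OC(=O)N(CCCCNC(=O)C(F)(F)F)CCCNC(=O)C(F)(F)F | intermediate
4 | N4-Boc-spermidine, tert-butyl N-(4-aminobutyl)-N-(3-aminopropyl)carbamate | CC(C)(C)OC(=O)N(CCCCN)CCCN | intermediate
5 | acryloyl chloride | C=CC(=O)Cl | starting material
6 | N1,N8-bis(acryloyl)-N4-Boc-spermidine | C=CC(=O)NCCCCN(C(=O)OC(C)(C)C)CCCNC(=O)C=C | intermediate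
7 | 4-bromocatechol, 4-bromobenzene-1,2-diol | Oc1ccc(Br)cc1O | starting material
8 | 5-bromo-2,2-dimethyl-1,3-benzodioxole | CC1(C)Oc2ccc(Br)cc2O1 | intermediate
9 | N4-Boc-N1,N8-bis(caffeoyl)spermidine bis(acetonide), both alkenes E | CC1(C)Oc2ccc(/C=C/C(=O)NCCCCN(C(=O)OC(C)(C)C)CCCNC(=O)/C=C/c3ccc4OC(C)(C)Oc4c3)cc2O1 | intermediate
10 | N1,N8-bis[(E)-caffeoyl]spermidine trifluoroacetate, N4 ammonium salt (formed in the flask, not isolated) | O=C(/C=C/c1ccc(O)c(O)c1)NCCCC[NH2+]CCCNC(=O)/C=C/c1ccc(O)c(O)c1.[O-]C(=O)C(F)(F)F | intermediate
11 | N1,N8-bis[(E)-caffeoyl]spermidine | O=C(/C=C/c1ccc(O)c(O)c1)NCCCCNCCCNC(=O)/C=C/c1ccc(O)c(O)c1 | target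

**Step count**

Total steps: 6. Longest linear sequence: 5 (steps 1, 2, 3, 5, 6 from spermidine); step 4 is a one-step side branch that joins at step 5.

**Steps most likely to fail**

Step 5. Oxidative addition into the electron-rich aryl bromide may be slow enough that the catalyst decays to metallic palladium and the coupling stalls after one end has reacted. The bis(acrylamide) may also oligomerise by radical or thermal pathways before both ends are arylated. Fallback: setting out from 8, a single Heck coupling with acrylic acid (Pd(OAc)2, P(o-tolyl)3, Et3N, MeCN, 90 °C) should give (E)-3-(2,2-dimethyl-1,3-benzodioxol-5-yl)prop-2-enoic acid F1. Two equivalents of this acid are then condensed with diamine 4 (DCC, HOBt, CH2Cl2/DMF, 0 °C → rt), which comes back to the route at 9. The aryl–vinyl bond is still made by the same Heck disconnection, but on a small monofunctional acrylate, and step 3 is no longer needed.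

Step 6. The tert-butyl cation released from the carbamate may alkylate the electron-rich ring once the catechol is unveiled, the robust aryl ketals may hydrolyse incompletely, and the free catechols may oxidise to o-quinones during neutralisation. Fallback: setting out from 9, anhydrous HCl in dioxane (4 M, 0 °C → rt) should remove only the carbamate, since the ketals cannot hydrolyse without water and the cation is swept out as 2-methylpropene before any free catechol exists. This gives N1,N8-bis(caffeoyl)spermidine bis(acetonide) hydrochloride F2. The ketals are then hydrolysed in a carbocation-free medium (2 M HCl in THF/H2O, 50 °C, argon) to N1,N8-bis(caffeoyl)spermidine hydrochloride F3, and bicarbonate neutralisation as in step 6 comes back to the route at 11.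

Step 3. Unreacted primary amine may add in conjugate fashion to acrylamide already formed, giving oligomers, and the product may polymerise on concentration. Fallback: setting out from 4, acylation with 3-chloropropanoyl chloride (NaHCO3 (aq)/CH2Cl2, 0 °C) should give N4-Boc-N1,N8-bis(3-chloropropanoyl)spermidine F4, which contains no Michael acceptor while free amine is still present. Once all amine is consumed, twofold dehydrochlorination (Et3N, MeCN, 70 °C) unveils both acrylamides and comes back to the route at 6.

**Further compounds**

F1 | step 5 | (E)-3-(2,2-dimethyl-1,3-benzodioxol-5-yl)prop-2-enoic acid | CC1(C)Oc2ccc(/C=C/C(=O)O)cc2O1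
F2 | step 6 | N1,N8-bis[(E)-caffeoyl]spermidine bis(acetonide) hydrochloride | CC1(C)Oc2ccc(/C=C/C(=O)NCCCC[NH2+]CCCNC(=O)/C=C/c3ccc4OC(C)(C)Oc4c3)cc2O1.[Cl-]
F3 | step 6 | N1,N8-bis[(E)-caffeoyl]spermidine hydrochloride | O=C(/C=C/c1ccc(O)c(O)c1)NCCCC[NH2+]CCCNC(=O)/C=C/c1ccc(O)c(O)c1.[Cl-]
F4 | step 3 | N4-Boc-N1,N8-bis(3-chloropropanoyl)spermidine | CC(C)(C)OC(=O)N(CCCCNC(=O)CCCl)CCCNC(=O)CCCl
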